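**Retrosynthetic overview**
- Target ⇐ cis-8,9-diol: acetate on the equatorial 8-OH (stannylene acetal), senecioate on the axial 9-OH. The isopropenyl group is carried as a tertiary alcohol through the oxidation and hydrogenation steps.
- 8α,9α-Diol and 10β-H ⇐ linear 1(10),8-dienone: OsO4 on C8=C9, then hydroxyl-directed hydrogenation of C1=C10.
- Dienone ⇐ enone ⇐ acid opening of the cyclobutane of a tricyclic enone; the CMe2 bridge becomes the C7 side chain.
- Tricyclic enone ⇐ aldol condensation ⇐ intermolecular Michael addition of the 3-methylnopinone enolate to (E)-pent-3-en-2-one (key C4–C5 bond).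
- Ring order: ring B is the six-membered ring of (+)-nopinone; ring A is closed second by the Michael/aldol (Robinson) pair.

Convention and assumption: eremophilane numbering (decalin C1–C10, methyls on C4 and C5, side chain C11–C13 on C7), β = face of the C5 methyl. The target is then 4β,5β-dimethyl, 7β-isopropenyl, 8α-OAc, 9α-O-senecioyl, 10β-H, i.e. (4S,5R,7R,8R,9S,10S). Commercial (1R)-(+)-nopinone is taken as enantiopure.

**Step 1**
Reactants: 1 (1R,5S)-(+)-nopinone
Product: 3 trans-3-methylnopinone, via lithium enolate 2 (not isolated)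
Conditions: LiN(i-Pr)2, THF, −78 °C; MeI, −78 → 0 °C
Reagents that add atoms: iodomethane, CI; lithium diisopropylamide, [Li+].CC(C)[N-]C(C)C (lithium stays only in 2)
Why: Kinetic enolate alkylation in which the bridgehead C1 cannot enolise, so only C3 is deprotonated and MeI enters anti to the gem-dimethyl bridge (this centre is flattened again in step 2, so its configuration does not matter).

**Step 2 (key step)**
Reactants: 3 trans-3-methylnopinone; 4 (E)-pent-3-en-2-one
Product: 6 Michael adduct 1,5-diketone, via sodium enolate 5 (not isolated)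
Conditions: NaH, 1,4-dioxane, 60 °C, then 10 °C; 4 added slowly, 10 °C → rt; AcOH quench
Reagents that add atoms: sodium hydride, [Na+].[H-] (sodium stays only in 5)
Why: Intermolecular Michael addition (first half of a Robinson annulation) in which the only possible enolate attacks the enone β-carbon from the face anti to the gem-dimethyl bridge, fixing C5 with its methyl syn to the bridge (later cis to the C7 side chain), while the sodium-bridged closed transition state in the non-polar solvent puts the new C4 methyl cis to the C5 methyl, as in classical eremophilane annulations.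

**Step 3**
Reactants: 6 Michael adduct 1,5-diketone
Product: 7 tricyclic enone
Conditions: KOH, MeOH, 50 °C
Reagents that add atoms: none
Why: Intramolecular aldol condensation in which the ring ketone cannot enolise (quaternary C5, bridgehead C9), so only the methyl-ketone enolate can close six-membered ring A onto C10, and dehydration gives the conjugated enone without touching a stereocentre.

**Step 4**
Reactants: 7 tricyclic enone
Product: 8 11-chloro enone
Conditions: HCl (g), AcOH, 15–20 °C
Reagents that add atoms: hydrogen chloride, Cl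
Why: Acid-promoted cyclobutane fragmentation (vinylogous retro-aldol type) in which protonation of the enone lets the strained C9–C11 bond break to the tertiary cation, chloride traps it and the dienol returns to the conjugated enone, C7 keeping its configuration.

**Step 5**
Reactants: 8 11-chloro enone
Product: 9 11-hydroxy enone
Conditions: Ag2O, acetone/H2O (3:1), rt, dark
Reagents that add atoms: water, O
Why: Silver-assisted SN1 hydrolysis of the tertiary chloride at a non-stereogenic carbon, giving the oxidation- and hydrogenation-stable precursor of the isopropenyl group.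

**Step 6**
Reactants: 9 11-hydroxy enone
Product: 10 11-hydroxy 1(10),8-dienone
Conditions: chloranil, t-BuOH, reflux
Reagents that add atoms: none
Why: Quinone dehydrogenation (hydride abstraction from C8 of the extended dienol), which gives the linear rather than the cross-conjugated dienone and changes no stereocentre.

**Step 7**
Reactants: 10 11-hydroxy 1(10),8-dienone
Product: 11 8α,9α,11-triol enone
Conditions: OsO4 (2 mol %), NMO, acetone/H2O (8:1), rt
Reagents that add atoms: osmium tetroxide, O=[Os](=O)(=O)=O; N-methylmorpholine N-oxide, C[N+]1([O-])CCOCC1; water, O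
Why: Upjohn dihydroxylation in which OsO4 takes the distal, less electron-poor C8=C9 bond of the dienone and adds syn from the α face, anti to the bulky allylic C7 side chain and to the C5 methyl, setting C8 and C9 together.

**Step 8**
Reactants: 11 8α,9α,11-triol enone
Product: 12 8,9-acetonide enone
Conditions: 2,2-dimethoxypropane, pyridinium p-toluenesulfonate (cat.), acetone, rt
Reagents that add atoms: 2,2-dimethoxypropane, COC(C)(C)OC
Why: Acid-catalysed transketalisation that selects the cis-1,2-diol (five-membered dioxolane) over the crowded six-membered acetal to the tertiary OH.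

**Step 9**
Reactants: 12 8,9-acetonide enone
Product: 13 2β-allylic alcohol
Conditions: NaBH4, CeCl3·7H2O, MeOH, −78 → −20 °C
Reagents that add atoms: none
Why: Luche 1,2-reduction in which hydride attacks the enone carbonyl axially from the α face, giving the pseudo-equatorial 2β-alcohol as 4-en-3-one steroids give 3β-ols.

**Step 10**
Reactants: 13 2β-allylic alcohol
Product: 14 cis-fused 2β-alcohol
Conditions: H2 (1 atm), [Ir(cod)(PCy3)(py)]PF6 (5 mol %), CH2Cl2, rt
Reagents that add atoms: none
Why: Hydroxyl-directed homogeneous hydrogenation in which the 2β-OH (helped by the β-face tertiary OH) binds the cationic iridium catalyst, so H2 is delivered to C1=C10 from the β face and C10 becomes 10β-H (cis ring fusion).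

**Step 11**
Reactants: 14 cis-fused 2β-alcohol
Product: 15 cis-fused 2-ketone
Conditions: Dess–Martin periodinane (1,1,1-triacetoxy-1,1-dihydro-1,2-benziodoxol-3(1H)-one), CH2Cl2, rt
Reagents that add atoms: none
Why: Dess–Martin oxidation of the only secondary alcohol; the tertiary OH is inert and C10, being β to the new ketone, cannot epimerise.

**Step 12**
Reactants: 15 cis-fused 2-ketone
Product: 16 isopropenyl acetonide ketone
Conditions: SOCl2, pyridine, CH2Cl2, −30 → 0 °C
Reagents that add atoms: none
Why: Dehydration through the chlorosulfite (E2 with pyridine) in which the axial H-7 is shielded by the syn-axial C9–O and C5–C4 bonds and the alternative tetrasubstituted alkene would suffer allylic strain against the C8 oxygen, so a methyl proton is lost and the isopropenyl group forms.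

**Step 13**
Reactants: 16 isopropenyl acetonide ketone
Product: 17 8α,9α-diol ketone
Conditions: AcOH/H2O (4:1), 45 °C
Reagents that add atoms: none
Why: Acid-catalysed acetal hydrolysis, mild enough to leave the isopropenyl group and the cis ring fusion untouched.

**Step 14**
Reactants: 17 8α,9α-diol ketone
Product: 19 8-acetate 9-alcohol, via stannylene acetal 18 (not isolated)
Conditions: Bu2SnO, toluene, reflux (Dean–Stark); then AcCl, 0 °C
Reagents that add atoms: dibutyltin oxide, CCCC[Sn](=O)CCCC (tin stays only in 18); acetyl chloride, CC(Cl)=O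
Why: Stannylene-acetal-mediated regioselective acylation, since in the cis-decalin chair (C5 methyl and C7 isopropenyl both equatorial on ring B) the 8-OH is equatorial and the 9-OH axial, and stannylene acetals of cis-diols acylate at the equatorial oxygen.

**Step 15**
Reactants: 19 8-acetate 9-alcohol
Product: 20 target CNP0150397.1
Conditions: 3-methylbut-2-enoyl chloride, pyridine, 4-(dimethylamino)pyridine (cat.), CH2Cl2, 0 °C → rt
Reagents that add atoms: 3-methylbut-2-enoyl chloride (senecioyl chloride), CC(C)=CC(Cl)=O
Why: Nucleophile-catalysed acylation (acylpyridinium transfer) of the remaining axial 9-OH, with pyridine as the only base so that the acid chloride is not deconjugated through a vinylketene and the 8-acetate does not migrate.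

**Compound list**
1 | (1R,5S)-(+)-nopinone (6,6-dimethylbicyclo[3.1.1]heptan-2-one) | CC1(C)[C@H]2CCC(=O)[C@@H]1C2 | starting material
2 | lithium C2–C3 enolate of nopinone | CC1(C)[C@H]2CC=C([O-])[C@@H]1C2.[Li+] | intermediate
3 | (1R,3S,5S)-3,6,6-trimethylbicyclo[3.1.1]heptan-2-one (trans-3-methylnopinone, methyl anti to the CMe2 bridge) | CC1(C)[C@H]2C[C@H](C)C(=O)[C@@H]1C2 | intermediate
4 | (E)-pent-3-en-2-one | C/C=C/C(C)=O | starting material
5 | sodium enolate of 3 | CC1(C)[C@H]2CC(C)=C([O-])[C@@H]1C2.[Na+] | intermediate
6 | (1R,3R,5R)-3,6,6-trimethyl-3-[(2S)-4-oxopentan-2-yl]bicyclo[3.1.1]heptan-2-one (side chain anti, 3-methyl syn to the CMe2 bridge) | CC1(C)[C@H]2C[C@](C)([C@@H](C)CC(C)=O)C(=O)[C@@H]1C2 | intermediate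
7 | tricyclic enone: 4β,5β-dimethyleremophil-1(10)-en-2-one skeleton with C11 (CMe2) still bonded to both C7 and C9 on the β face | CC1(C)[C@H]2C[C@]3(C)[C@@H](C)CC(=O)C=C3[C@@H]1C2 | intermediate
8 | 11-chloro-4β,5β-dimethyl-7αH-eremophil-1(10)-en-2-one (7β-(2-chloropropan-2-yl)) | CC(C)(Cl)[C@H]1C[C@@]2(C)C(=CC(=O)C[C@@H]2C)CC1 | intermediate
9 | 11-hydroxy-4β,5β-dimethyl-7αH-eremophil-1(10)-en-2-one | CC(C)(O)[C@H]1C[C@@]2(C)C(=CC(=O)C[C@@H]2C)CC1 | intermediate
10 | 11-hydroxy-4β,5β-dimethyl-7αH-eremophila-1(10),8-dien-2-one | CC(C)(O)[C@H]1C[C@@]2(C)C(=CC(=O)C[C@@H]2C)C=C1 | intermediate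
11 | 8α,9α,11-trihydroxy-4β,5β-dimethyl-7αH-eremophil-1(10)-en-2-one | CC(C)(O)[C@H]1C[C@@]2(C)C(=CC(=O)C[C@@H]2C)[C@H](O)[C@@H]1O | intermediate
12 | 8α,9α-O-isopropylidene derivative of 11 | CC(C)(O)[C@H]1C[C@@]2(C)C(=CC(=O)C[C@@H]2C)[C@@H]3OC(C)(C)O[C@H]13 | intermediate
13 | 8α,9α-O-isopropylidene-eremophil-1(10)-ene-2β,11-diol | CC(C)(O)[C@H]1C[C@@]2(C)C(=C[C@H](O)C[C@@H]2C)[C@@H]3OC(C)(C)O[C@H]13 | intermediate
14 | 8α,9α-O-isopropylidene-10βH-eremophilane-2β,11-diol (cis-fused) | CC(C)(O)[C@H]1C[C@@]2(C)[C@H](C[C@H](O)C[C@@H]2C)[C@@H]3OC(C)(C)O[C@H]13 | intermediate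
15 | 11-hydroxy-8α,9α-O-isopropylidene-10βH-eremophilan-2-one | CC(C)(O)[C@H]1C[C@@]2(C)[C@H](CC(=O)C[C@@H]2C)[C@@H]3OC(C)(C)O[C@H]13 | intermediate
16 | 8α,9α-O-isopropylidene-10βH-eremophil-11-en-2-one | C=C(C)[C@H]1C[C@@]2(C)[C@H](CC(=O)C[C@@H]2C)[C@@H]3OC(C)(C)O[C@H]13 | intermediate
17 | 8α,9α-dihydroxy-10βH-eremophil-11-en-2-one | C=C(C)[C@H]1C[C@@]2(C)[C@H](CC(=O)C[C@@H]2C)[C@H](O)[C@@H]1O | intermediate
18 | 8,9-O-dibutylstannylene acetal of 17 | C=C(C)[C@H]1C[C@@]2(C)[C@H](CC(=O)C[C@@H]2C)[C@@H]3O[Sn](CCCC)(CCCC)O[C@H]13 | intermediate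
19 | 8α-acetoxy-9α-hydroxy-10βH-eremophil-11-en-2-one | C=C(C)[C@H]1C[C@@]2(C)[C@H](CC(=O)C[C@@H]2C)[C@H](O)[C@@H]1OC(C)=O | intermediate
20 | (4S,5R,7R,8R,9S,10S)-8-acetoxy-2-oxoeremophil-11-en-9-yl 3-methylbut-2-enoate (CNP0150397.1) | C=C(C)[C@H]1C[C@@]2(C)[C@H](CC(=O)C[C@@H]2C)[C@H](OC(=O)C=C(C)C)[C@@H]1OC(C)=O | target

**Totals**
Total steps: 15. Longest linear sequence: 15 steps (from 1; 4 enters at step 2).

**Steps most likely to fail**

Step 2 (Michael addition). The hindered enolate may react slowly while the enone polymerises, and the C4 methyl ratio is not guaranteed. The fallback sets out from 3: LiN(i-Pr)2 then Me3SiCl gives the trimethylsilyl enol ether F1 (only one regioisomer is possible). A Mukaiyama–Michael addition of this ether to 4 with TiCl4 in CH2Cl2 at −78 °C, followed by aqueous work-up, comes back to the route at 6. This Lewis-acid, open-transition-state addition is irreversible, still enters anti to the bridge, and has an independent C4 selectivity. Any C4 epimer is removed at 7.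

Step 6 (chloranil dehydrogenation). Conversion may stall or the cross-conjugated dienone may form. The fallback sets out from 9: Me3SiOTf and Et3N in CH2Cl2 give the bis-silyl extended dienol ether F2 (C2-silyloxy 1,9(10)-diene, tertiary OH also silylated). Saegusa–Ito oxidation with Pd(OAc)2 (divalent palladium) in MeCN gives the 11-O-trimethylsilyl dienone F3. Dilute HCl in THF removes the silyl ether and comes back to the route at 10.

Step 10 (directed hydrogenation). The hindered trisubstituted alkene may react slowly, or the catalyst may be deactivated. The fallback sets out from 12 and hydrogenates the enone itself with H2 (1 atm) and 10% Pd/C in pyridine, coming back to the route at 15 and skipping steps 9 to 11. The α-face dioxolane and the known preference of angular-methyl octalones for cis-fused products in basic media should give 10β-H. This fallback makes no new compound (F0).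

**Further compounds**
F1 | step 2 | (1R,5R)-3,6,6-trimethyl-2-(trimethylsilyloxy)bicyclo[3.1.1]hept-2-ene | CC1(C)[C@H]2CC(C)=C(O[Si](C)(C)C)[C@@H]1C2
F2 | step 6 | 2,11-bis(trimethylsilyloxy)-4β,5β-dimethyl-7αH-eremophila-1,9-diene | CC(C)(O[Si](C)(C)C)[C@H]1C[C@@]2(C)C(C=C(O[Si](C)(C)C)C[C@@H]2C)=CC1
F3 | step 6 | 11-(trimethylsilyloxy)-4β,5β-dimethyl-7αH-eremophila-1(10),8-dien-2-one | CC(C)(O[Si](C)(C)C)[C@H]1C[C@@]2(C)C(=CC(=O)C[C@@H]2C)C=C1
F0 | step 10 | none | none
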